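**Two peaks.** Count the enzyme first. L goes to X, so the two share the charge, and each flask asks which of them holds more than half of it.

in all of them: L 20 mM; G 0.58 µM; time 8.0 min
- alpha: E 0.01 mol%
- eta: E 0.012 mol%

    L + E → X + E, rate k1*[L]*[E]/(1 + ([L]/Km1) + ([X]/Kp1)) (Km1 = 9.6 mM, Kp1 = 17 mM, k1 = 2.1 × 10⁵ L mol⁻¹ min⁻¹)
    E + G → E.G (k2 = 1.0 × 10⁵ L mol⁻¹ s⁻¹)
    E → Q (k3 = 0.072 min⁻¹)

1. which of these there is most of at the end, counted by the L in it, alpha (L / X)
2. which of these there is most of at the end, counted by the L in it, eta (L / X)
3. the largest of these amounts at the end, in percent of the L charged, alpha
4. the largest of these amounts at the end, in percent of the L charged, eta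

**First estimate.** Alpha charges 2.00 µM of E. At the start L falls at a fractional rate of 0.136 min⁻¹, and held for 8.0 min that converts 66.4%, which puts X ahead.

**Doubt about G.** That estimate counts E that is not working. G meets E within about 5.00 s, far shorter than the run, and G is the limiting reagent of that step, with 0.58 µM against the E charged. So alpha keeps 1.42 µM, and eta keeps 1.82 µM of its 2.40 µM.

**Doubt about decay.** E also turns into Q, so what remains works for an effective 6.08 min, not 8.0 min. The first step's rate constant times the enzyme left after G times that effective time gives 1.81 in alpha and 2.32 in eta; this product is the dose D, the enzyme exposure.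

**Doubt about drift.** The rate does not hold still, since cL falls while cX enters the denominator. Integrating the rate law gives D = a·ln(starting cL / cL) + b·x, where x is the fraction converted, a is 2.18 and b is 0.907. Reaching half takes a dose B of 1.96. The dose in alpha is smaller than B. The dose in eta is larger than B. The slope of the rule at that point turns these gaps into 47.2% of X in alpha and 56.9% in eta. We commit to L leading alpha at 52.8% and X leading eta at 56.9%.

**The result.** The forecast gives L at 52.6% in alpha and X at 56.6% in eta, noting that “the 20% extra enzyme is about 28% extra active enzyme after titration”. The simulation gives L at 52.8% in alpha and X at 56.6% in eta.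

**Dose reused.** The higher loading of E is the main reason X stands higher in eta than in alpha: eta set back to the loading of alpha gives 47.2% of X against 56.6%. In dose, that loading is the step from 1.81 to 2.32, which crosses B. The neighbour of eta with G cut to 1.4 × 10⁻⁴ mM has a dose of 2.89, and the rule turns its 65.2% of X into a dose of 2.89.

(The constants were set for the occasion; no experiment stands behind them.)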